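**Retrosynthetic overview**
1. C11–C12 (last step): nickel-catalysed, enantioconvergent radical coupling of dienyl iodide 18 with racemic allylic chloride 4 joins the two halves and sets C12.
2. C3–C4: hydroboration of methyl alkyne 14, boron-to-zinc exchange and ligand-controlled alkenylzinc addition to propanal set C3 and the 4E olefin.
3. C6–C7: BF3-promoted addition of chiral allenylstannane 13 to dienal 9 sets the 6,7-syn pair.
4. C8=C9 by Wittig olefination, C10=C11 by carboalumination of prop-2-yn-1-ol; chloride 4 from styrene and but-3-en-2-ol by cross-metathesis.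
5. No ring is formed; the only ring (phenyl) arrives with styrene.

Target as read from the SMILES: (3R,4E,6S,7R,8E,10E,12S,13E)-4,6,8,10,12-pentamethyl-14-phenyltetradeca-4,8,10,13-tetraene-3,7-diol, with Me-6 and OH-7 syn.

The enantiomer of the indanyl bis(oxazoline) ligand that gives 12S in step 9 is not assigned in advance; the sense is checked on the model pair 4 + 7.

**Step 1**
Reactants: 1 styrene; 2 but-3-en-2-ol (racemic)
Product: 3 rac-(E)-4-phenylbut-3-en-2-ol
Conditions: second-generation Grubbs catalyst RuCl2(=CHPh)(PCy3)(H2IMes) (2 mol%), 1 (3 equiv), CH2Cl2, 40 °C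
Reagents that add atoms: none
Why: Olefin cross-metathesis of a styrene with a secondary allylic alcohol is E-selective under thermodynamic control; the carbinol centre is left racemic because step 9 erases it.

**Step 2**
Reactants: 3 rac-(E)-4-phenylbut-3-en-2-ol
Product: 4 rac-(E)-(3-chlorobut-1-en-1-yl)benzene
Conditions: SOCl2 (1.2 equiv), Et2O, 0 °C; volatiles removed, used crude
Reagents that add atoms: thionyl chloride O=S(Cl)Cl
Why: Chlorodehydroxylation of an allylic alcohol; any allylic transposition converges on the conjugated chloride, and both regioisomers would give the same allyl radical in step 9.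

**Step 3**
Reactants: 5 prop-2-yn-1-ol
Product: 7 (E)-3-iodo-2-methylprop-2-en-1-ol, via alkenylalane 6 (not isolated)
Conditions: AlMe3 (3 equiv), Cp2ZrCl2 (0.25 equiv), CH2Cl2, 0 °C to rt; I2, THF, −30 to 0 °C; aq. K2CO3
Reagents that add atoms: trimethylaluminium C[Al](C)C; iodine II
Why: Negishi zirconium-catalysed carboalumination adds Me and Al syn across the alkyne, and iodinolysis with retention fixes the E geometry of the future C10=C11 bond.

**Step 4**
Reactants: 7 (E)-3-iodo-2-methylprop-2-en-1-ol
Product: 9 (2E,4E)-5-iodo-2,4-dimethylpenta-2,4-dienal, via iodoenal 8 (not isolated)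
Conditions: activated MnO2 (15 equiv), Ph3P=C(CH3)CHO (1.5 equiv), toluene, rt then 80 °C, dark
Reagents that add atoms: 2-(triphenylphosphoranylidene)propanal CC(C=O)=P(c1ccccc1)(c1ccccc1)c1ccccc1
Why: Tandem allylic oxidation–Wittig olefination traps the volatile, light-sensitive iodoenal as it forms; the stabilised α-methyl ylide gives the E trisubstituted C8=C9 bond.

**Step 5**
Reactants: 10 pent-3-yn-2-one
Product: 11 (S)-pent-3-yn-2-ol
Conditions: RuCl[(S,S)-TsDPEN](p-cymene) (0.5 mol%), KOH (1 mol%), i-PrOH, rt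
Reagents that add atoms: none
Why: Noyori asymmetric transfer hydrogenation of an ynone; the alkynyl group plays the role of the aryl group of acetophenone, so the (S,S) catalyst gives the S carbinol.

**Step 6**
Reactants: 11 (S)-pent-3-yn-2-ol
Product: 13 (Ra)-tributyl(penta-2,3-dien-2-yl)stannane, via mesylate 12 (not isolated)
Conditions: n-BuLi, THF, −78 °C; MsCl, −78 to −40 °C; cannulated into Bu3SnLi (from Bu3SnH, LiN(iPr)2)/CuBr·SMe2, THF, −78 °C
Reagents that add atoms: tributylstannyllithium [Li][Sn](CCCC)(CCCC)CCCC; methanesulfonyl chloride CS(=O)(=O)Cl (stays only in 12)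
Why: Marshall allenylstannane synthesis; the stannylcopper reagent displaces the propargylic mesylate by anti SN2′, turning the S centre into the Ra allene axis.

**Step 7**
Reactants: 9 (2E,4E)-5-iodo-2,4-dimethylpenta-2,4-dienal; 13 (Ra)-tributyl(penta-2,3-dien-2-yl)stannane
Product: 14 (1E,3E,5R,6S)-1-iodo-2,4,6-trimethylnona-1,3-dien-7-yn-5-ol
Conditions: 13 (1.4 equiv), BF3·OEt2 (1.5 equiv), CH2Cl2, −78 °C; aq. NaHCO3
Reagents that add atoms: none
Why: Marshall BF3-promoted anti SE2′ addition through an open transition state gives the syn homopropargylic alcohol; anti SN2′ followed by anti SE2′ is net retention, so the S carbinol of 11 becomes 6S, and the syn preference then sets 7R (target numbering).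

**Step 8**
Reactants: 14 (1E,3E,5R,6S)-1-iodo-2,4,6-trimethylnona-1,3-dien-7-yn-5-ol; 15 propanal
Product: 18 (3R,4E,6S,7R,8E,10E)-11-iodo-4,6,8,10-tetramethylundeca-4,8,10-triene-3,7-diol, via alkenylborane 16 (not isolated), via alkenylzinc 17 (not isolated)
Conditions: Cy2BH (2.2 equiv), toluene, 0 °C to rt; Me2Zn (3 equiv), −78 °C; (2S)-(−)-3-exo-morpholinoisoborneol [(−)-MIB] (10 mol%), 15 (1.5 equiv), −30 to 0 °C; aq. NH4Cl, then ethanolamine
Reagents that add atoms: none
Why: Oppolzer–Walsh sequence: syn hydroboration puts boron on the less hindered, methyl-bearing alkyne carbon, boron-to-zinc exchange and addition go with retention to give the 4E olefin, and the (−)-MIB–zinc catalyst delivers the alkenyl group to the Si face of propanal to give 3R.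

**Step 9 (key step)**
Reactants: 18 (3R,4E,6S,7R,8E,10E)-11-iodo-4,6,8,10-tetramethylundeca-4,8,10-triene-3,7-diol; 4 rac-(E)-(3-chlorobut-1-en-1-yl)benzene (2 equiv)
Product: 19 (3R,4E,6S,7R,8E,10E,12S,13E)-4,6,8,10,12-pentamethyl-14-phenyltetradeca-4,8,10,13-tetraene-3,7-diol
Conditions: NiCl2(dme) (10 mol%), cis-fused 2,2'-(cyclopropane-1,1-diyl)bis(3a,8a-dihydro-8H-indeno[1,2-d]oxazole) (12 mol%, enantiomer giving 12S), Mn powder (3 equiv), DMA, 0 °C, dark
Reagents that add atoms: none
Why: Proposed new method: zerovalent nickel–bis(oxazoline) inserts into the C11–I bond of 18 to give an alkenyl complex of divalent nickel, a monovalent nickel halide abstracts chlorine from either enantiomer of 4 to give the planar 1-methyl-3-phenylallyl radical, the radical is captured at nickel, and the trivalent alkenyl(allyl)nickel complex reductively eliminates at the methyl-bearing terminus (less hindered, keeps the E styrene conjugated) with the ligand selecting the face that gives 12S, while Mn powder turns the catalyst over; the closest known reaction types are the nickel/bis(oxazoline)-catalysed enantioselective reductive cross-coupling of alkenyl bromides with racemic secondary benzylic chlorides and the nickel-catalysed enantioconvergent Negishi coupling of racemic secondary allylic chlorides.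

**Compound list**
1 | styrene | C=Cc1ccccc1 | starting material
2 | but-3-en-2-ol (racemic) | CC(O)C=C | starting material
3 | rac-(E)-4-phenylbut-3-en-2-ol | CC(O)/C=C/c1ccccc1 | intermediate
4 | rac-(E)-(3-chlorobut-1-en-1-yl)benzene | CC(Cl)/C=C/c1ccccc1 | intermediate
5 | prop-2-yn-1-ol | OCC#C | starting material
6 | (E)-[3-(dimethylalumanyl)-2-methylprop-2-en-1-yl]oxy(dimethyl)alumane | C[Al](C)OC/C(C)=C/[Al](C)C | intermediate
7 | (E)-3-iodo-2-methylprop-2-en-1-ol | OC/C(C)=C/I | intermediate
8 | (E)-3-iodo-2-methylprop-2-enal | O=C/C(C)=C/I | intermediate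
9 | (2E,4E)-5-iodo-2,4-dimethylpenta-2,4-dienal | O=C/C(C)=C/C(C)=C/I | intermediate
10 | pent-3-yn-2-one | CC#CC(C)=O | starting material
11 | (S)-pent-3-yn-2-ol | C[C@H](O)C#CC | intermediate
12 | (S)-pent-3-yn-2-yl methanesulfonate | C[C@H](OS(C)(=O)=O)C#CC | intermediate
13 | (Ra)-tributyl(penta-2,3-dien-2-yl)stannane | CCCC[Sn](CCCC)(CCCC)C(C)=[C@]=C([H])C | intermediate
14 | (1E,3E,5R,6S)-1-iodo-2,4,6-trimethylnona-1,3-dien-7-yn-5-ol | CC#C[C@H](C)[C@@H](O)/C(C)=C/C(C)=C/I | intermediate
15 | propanal | CCC=O | starting material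
16 | alkenylborane: 14 after O-borylation and syn hydroboration, Cy2B on the methyl-bearing carbon (C4), trans to C6 | C1CCCCC1B(C1CCCCC1)/C(C)=C/[C@H](C)[C@@H](OB(C1CCCCC1)C1CCCCC1)/C(C)=C/C(C)=C/I | intermediate
17 | alkenyl(methyl)zinc: 16 with MeZn in place of the C4 boryl group | C[Zn]/C(C)=C/[C@H](C)[C@@H](OB(C1CCCCC1)C1CCCCC1)/C(C)=C/C(C)=C/I | intermediate
18 | (3R,4E,6S,7R,8E,10E)-11-iodo-4,6,8,10-tetramethylundeca-4,8,10-triene-3,7-diol | CC[C@@H](O)/C(C)=C/[C@H](C)[C@@H](O)/C(C)=C/C(C)=C/I | intermediate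
19 | (3R,4E,6S,7R,8E,10E,12S,13E)-4,6,8,10,12-pentamethyl-14-phenyltetradeca-4,8,10,13-tetraene-3,7-diol | CC[C@@H](O)/C(C)=C/[C@H](C)[C@@H](O)/C(C)=C/C(C)=C/[C@@H](C)/C=C/c1ccccc1 | target

**Step count and risks**
Total steps: 9. Longest linear sequence: 5 (steps 3, 4, 7, 8, 9 from prop-2-yn-1-ol; equally 5, 6, 7, 8, 9 from pent-3-yn-2-one). C3 and C12 are set by catalysts remote from the other centres, so the final product will need HPLC removal of minor diastereomers.

Most likely to fail:

1. Step 9. It is an unprecedented substrate class on the most advanced intermediate. The risks are coupling at the benzylic terminus, modest selectivity at C12, homocoupling of 18, and etherification of the free hydroxyls by ionised 4. The fallback sets out from 3 and 18 and comes back at 19, and replaces the radical union by a stereospecific two-electron one. Alcohol 3 is resolved with Candida antarctica lipase B and vinyl acetate to (R,E)-4-phenylbut-3-en-2-yl acetate F1, the S alcohol being left behind. Iodide 18 is borylated with B2pin2, PdCl2(PPh3)2 and KOPh to the alkenyl pinacol boronate F2. F1 and F2 are then joined by a Pd(PPh3)4/CsF allyl–alkenyl Suzuki coupling, in which ionisation with inversion and reductive elimination with retention turn the R acetate into 12S.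

2. Step 7. The conjugated dienal is a weak electrophile and the syn:anti ratio is best documented for α-branched saturated aldehydes. The fallback sets out from 9 and comes back at 18, puts the 6,7-syn pair under auxiliary control and also bypasses step 8. A boron-mediated Evans syn aldol of (R)-4-benzyl-3-propanoyloxazolidin-2-one (Bu2BOTf, iPr2NEt) with 9 gives (4R)-4-benzyl-3-[(2R,3R,4E,6E)-3-hydroxy-7-iodo-2,4,6-trimethylhepta-4,6-dienoyl]oxazolidin-2-one F3. AlMe3/MeNHOMe·HCl gives the Weinreb amide F4, and Et3SiCl/imidazole its triethylsilyl ether F5. iBu2AlH gives the aldehyde F6. A Horner–Wadsworth–Emmons reaction with diethyl (3-oxopentan-2-yl)phosphonate and Ba(OH)2 gives the E enone F7. Reduction with (S)-2-methyl-CBS-oxazaborolidine/BH3·SMe2 gives the 3R allylic alcohol F8, and Bu4NF then gives 18.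

3. Step 8. The risks are hydroboration regioselectivity, slow boron-to-zinc exchange for a trisubstituted alkenyl group, and limited selectivity at C3 with a linear aldehyde in the presence of the substrate's own alkoxide. The fallback sets out from 14 and comes back at 18, and reverses the roles at C3. Hydrozirconation of 14 with Cp2Zr(H)Cl (3 equiv), insertion of n-BuNC and hydrolysis with aq. AcOH give the enal (2E,4S,5R,6E,8E)-5-hydroxy-9-iodo-2,4,6,8-tetramethylnona-2,6,8-trienal F9. Ethyl is then added with Et2Zn under (+)-MIB catalysis to give 18 with 3R.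

**Further compounds**
F1 | step 9 | (R,E)-4-phenylbut-3-en-2-yl acetate | C[C@@H](OC(C)=O)/C=C/c1ccccc1
F2 | step 9 | (3R,4E,6S,7R,8E,10E)-4,6,8,10-tetramethyl-11-(4,4,5,5-tetramethyl-1,3,2-dioxaborolan-2-yl)undeca-4,8,10-triene-3,7-diol | CC[C@@H](O)/C(C)=C/[C@H](C)[C@@H](O)/C(C)=C/C(C)=C/B1OC(C)(C)C(C)(C)O1
F3 | step 7 | (4R)-4-benzyl-3-[(2R,3R,4E,6E)-3-hydroxy-7-iodo-2,4,6-trimethylhepta-4,6-dienoyl]oxazolidin-2-one | O=C(N1[C@H](Cc2ccccc2)COC1=O)[C@H](C)[C@@H](O)/C(C)=C/C(C)=C/I
F4 | step 7 | (2R,3R,4E,6E)-3-hydroxy-7-iodo-N-methoxy-N,2,4,6-tetramethylhepta-4,6-dienamide | CON(C)C(=O)[C@H](C)[C@@H](O)/C(C)=C/C(C)=C/I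
F5 | step 7 | (2R,3R,4E,6E)-7-iodo-N-methoxy-N,2,4,6-tetramethyl-3-(triethylsilyloxy)hepta-4,6-dienamide | CON(C)C(=O)[C@H](C)[C@@H](O[Si](CC)(CC)CC)/C(C)=C/C(C)=C/I
F6 | step 7 | (2R,3R,4E,6E)-7-iodo-2,4,6-trimethyl-3-(triethylsilyloxy)hepta-4,6-dienal | O=C[C@H](C)[C@@H](O[Si](CC)(CC)CC)/C(C)=C/C(C)=C/I
F7 | step 7 | (4E,6S,7R,8E,10E)-11-iodo-4,6,8,10-tetramethyl-7-(triethylsilyloxy)undeca-4,8,10-trien-3-one | CCC(=O)/C(C)=C/[C@H](C)[C@@H](O[Si](CC)(CC)CC)/C(C)=C/C(C)=C/I
F8 | step 7 | (3R,4E,6S,7R,8E,10E)-11-iodo-4,6,8,10-tetramethyl-7-(triethylsilyloxy)undeca-4,8,10-trien-3-ol | CC[C@@H](O)/C(C)=C/[C@H](C)[C@@H](O[Si](CC)(CC)CC)/C(C)=C/C(C)=C/I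
F9 | step 8 | (2E,4S,5R,6E,8E)-5-hydroxy-9-iodo-2,4,6,8-tetramethylnona-2,6,8-trienal | O=C/C(C)=C/[C@H](C)[C@@H](O)/C(C)=C/C(C)=C/I
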